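**Retrosynthetic overview**

- Fragransin B1 ⇐ all-cis 2,5-diaryl-3,4-dimethyltetrahydrofuran, by epimerising the two benzylic ring carbons. Each para-OH makes its benzylic C–O bond ionisable, and the target (each aryl trans to the neighbouring methyl) is the thermodynamic sink of the cis-3,4-dimethyl series.
- All-cis tetrahydrofuran ⇐ 2,5-diaryl-3,4-dimethylfuran, by one-face hydrogenation that sets all four stereocentres, the cis-dimethyl pair included.
- Furan ⇐ aryl ethyl ketone + propenylarene by oxidative [3+2] annulation. The ketone supplies O1, C2 and C3, the alkene C4 and C5; bonds C3–C4 and O1–C5 form in one operation. This is a cross 8–8' coupling of two C6–C3 units, as in lignan biosynthesis.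
- Enabling feature: the ring O lies between two aryl-bearing carbons and every ring carbon carries one H. The ring can therefore be built flat as a furan, whose O1–C2=C3 part is the enol of a propiophenone and whose C4=C5 part is a β-methylstyrene.
- Only ring: the oxolane, formed in step 6 at the furan level. The ketone comes from syringaldehyde, the alkene from 4-allyl-2,6-dimethoxyphenol.

Key step: step 6

Remark: the target SMILES is the achiral meso isomer (2,3-trans, 3,4-cis, 4,5-trans; both aryl groups on one face, both methyls on the other), so only relative configuration has to be controlled.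

**Route**

Step 1
Reactants: 1 syringaldehyde
Product: 2 rac-1-(4-hydroxy-3,5-dimethoxyphenyl)propan-1-ol
Conditions: EtMgBr (3 equiv), THF, 0 °C → rt; then aq. NH4Cl
Reagents that add atoms: ethylmagnesium bromide, CC[Mg]Br
Why: Grignard addition, in which the first equivalent deprotonates the phenol and a further equivalent adds to the aldehyde of the magnesium phenoxide; the new carbinol centre is racemic and is removed in step 2.

Step 2
Reactants: 2 rac-1-(4-hydroxy-3,5-dimethoxyphenyl)propan-1-ol
Product: 3 1-(4-hydroxy-3,5-dimethoxyphenyl)propan-1-one (propiosyringone)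
Conditions: DDQ (1.1 equiv), 1,4-dioxane, rt
Reagents that add atoms: none
Why: DDQ dehydrogenation of a p-hydroxybenzylic alcohol (benzylic oxidation by hydride abstraction, assisted by the para oxygen) should stop at the aryl ketone.

Step 3
Reactants: 3 propiosyringone
Product: 4 2,6-dimethoxy-4-propanoylphenyl acetate
Conditions: Ac2O, pyridine, DMAP (cat.), CH2Cl2, rt
Reagents that add atoms: acetic anhydride, CC(=O)OC(C)=O
Why: DMAP-catalysed O-acylation gives the aryl acetate, which blocks phenoxyl-radical formation in step 6, adds no weak C–H bond, survives hydrogenation and leaves by acid methanolysis in step 8.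

Step 4
Reactants: 5 4-allyl-2,6-dimethoxyphenol
Product: 6 4-allyl-2,6-dimethoxyphenyl acetate
Conditions: Ac2O, pyridine, DMAP (cat.), CH2Cl2, rt
Reagents that add atoms: acetic anhydride, CC(=O)OC(C)=O
Why: The same O-acylation, which leaves the terminal alkene untouched.

Step 5
Reactants: 6 4-allyl-2,6-dimethoxyphenyl acetate
Product: 7 (E)-2,6-dimethoxy-4-(prop-1-en-1-yl)phenyl acetate
Conditions: RuHCl(CO)(PPh3)3 (1 mol %), toluene, 80 °C
Reagents that add atoms: none
Why: Ruthenium-hydride-catalysed alkene isomerisation (hydrometalation/β-hydride elimination) moves the double bond into conjugation and should give mainly the (E)-alkene, whose geometry does not matter because step 6 erases it.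

Step 6
Reactants: 4 2,6-dimethoxy-4-propanoylphenyl acetate; 7 (E)-2,6-dimethoxy-4-(prop-1-en-1-yl)phenyl acetate
Product: 9 2,5-bis(4-acetoxy-3,5-dimethoxyphenyl)-3,4-dimethylfuran, via dihydrofuran 8 (not isolated)
Conditions: CuBr·SMe2 (20 mol %), (tBuO)2 (4 equiv), 7 (2 equiv), PhCl, 120 °C, under argon
Reagents that add atoms: none
Why: Monovalent copper cleaves the peroxide to tert-butoxyl radical and divalent copper, which convert ketone 4 (through its copper enolate or by H-abstraction) into the secondary α-keto radical; this electrophilic radical adds to the methyl-bearing alkene carbon of the electron-rich styrene 7 (C3–C4 bond), divalent copper oxidises the resulting benzylic radical to the cation (or a trivalent organocopper species), the ketone oxygen traps it (O1–C5 bond), and deprotonation gives dihydrofuran 8, which a second H-abstraction/oxidation/deprotonation at its benzylic, oxygen-bearing C–H aromatises to furan 9. The closest known reaction type is the copper-catalysed oxidative [3+2] annulation of aryl alkyl ketones with aryl olefins to 2,5-diarylfurans, a relative of the Mn(OAc)3/Cu(OAc)2 dihydrofuran synthesis. The one ring closes by attack of the carbonyl (enol) oxygen on the benzylic cation, a five-membered O-cyclisation of a γ-cationic ketone in which the former C=O bond ends inside the ring, as in a Paal–Knorr closure. No stereocentre survives the step, because the product is a planar furan, and this is intended: the four stereocentres are set afterwards by hydrogenation and equilibration, so neither the E/Z ratio of 7 nor the diastereomer ratio of 8 matters. The selectivity needed is regiochemical (attack at the β-carbon of the propenyl group, not at the benzylic carbon) and is secured by the aryl ring of 7, which stabilises the adduct radical and cation only in this orientation, while an excess of 7 favours cross-coupling over homo-coupling of 4. The acetates keep the phenols from oxidation to phenoxyl radicals and, unlike benzyl ethers, add no weak C–H bond for tert-butoxyl radicals.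

Step 7
Reactants: 9 2,5-bis(4-acetoxy-3,5-dimethoxyphenyl)-3,4-dimethylfuran
Product: 10 (2R,3S,4R,5S)-2,5-bis(4-acetoxy-3,5-dimethoxyphenyl)-3,4-dimethyltetrahydrofuran (all-cis, meso)
Conditions: H2 (5 atm), 10% Pd/C, EtOAc, 40 °C
Reagents that add atoms: none
Why: Heterogeneous catalytic hydrogenation of the furan should deliver all four hydrogens to the face bound to the metal (the dihydrofuran stage re-adsorbs through its less hindered, hydrogen-bearing face), which sets C2–C5 all-cis and fixes the cis-3,4-dimethyl relationship, while the neutral solvent and the acetoxy-deactivated aryl rings hold back hydrogenolysis of the benzylic C–O bonds.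

Step 8
Reactants: 10 all-cis tetrahydrofuran diacetate
Product: 13 fragransin B1, via all-cis bisphenol 11 (not isolated), via mono-epimer 12 (not isolated)
Conditions: HCl (1.25 M in MeOH), 45 °C, under argon
Reagents that add atoms: none
Why: Acid-catalysed transesterification frees both phenols, after which the para-hydroxy groups allow reversible acid-catalysed opening of the C2–O and C5–O bonds to p-hydroxybenzyl cations (protonated p-quinone methides) and re-closure (SN1 epimerisation, as in the acid epimerisation of furofuran lignans), so that under thermodynamic control each aryl group should move trans to its neighbouring methyl while the non-epimerisable C3 and C4 stay cis, giving the meso 2,3-trans-3,4-cis-4,5-trans isomer.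

**Compound list**

1 | syringaldehyde (4-hydroxy-3,5-dimethoxybenzaldehyde) | COc1cc(C=O)cc(OC)c1O | starting material
2 | rac-1-(4-hydroxy-3,5-dimethoxyphenyl)propan-1-ol | CCC(O)c1cc(OC)c(O)c(OC)c1 | intermediate
3 | 1-(4-hydroxy-3,5-dimethoxyphenyl)propan-1-one (propiosyringone) | CCC(=O)c1cc(OC)c(O)c(OC)c1 | intermediate
4 | 2,6-dimethoxy-4-propanoylphenyl acetate | CCC(=O)c1cc(OC)c(OC(C)=O)c(OC)c1 | intermediate
5 | 4-allyl-2,6-dimethoxyphenol | C=CCc1cc(OC)c(O)c(OC)c1 | starting material
6 | 4-allyl-2,6-dimethoxyphenyl acetate | C=CCc1cc(OC)c(OC(C)=O)c(OC)c1 | intermediate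
7 | (E)-2,6-dimethoxy-4-(prop-1-en-1-yl)phenyl acetate | C/C=C/c1cc(OC)c(OC(C)=O)c(OC)c1 | intermediate
8 | 2,5-bis(4-acetoxy-3,5-dimethoxyphenyl)-3,4-dimethyl-2,3-dihydrofuran (cis/trans mixture, racemic; not isolated) | CC1=C(c2cc(OC)c(OC(C)=O)c(OC)c2)OC(c2cc(OC)c(OC(C)=O)c(OC)c2)C1C | intermediate
9 | 2,5-bis(4-acetoxy-3,5-dimethoxyphenyl)-3,4-dimethylfuran | Cc1c(-c2cc(OC)c(OC(C)=O)c(OC)c2)oc(-c2cc(OC)c(OC(C)=O)c(OC)c2)c1C | intermediate
10 | (2R,3S,4R,5S)-2,5-bis(4-acetoxy-3,5-dimethoxyphenyl)-3,4-dimethyltetrahydrofuran (all-cis, meso) | COc1cc([C@@H]2O[C@H](c3cc(OC)c(OC(C)=O)c(OC)c3)[C@H](C)[C@@H]2C)cc(OC)c1OC(C)=O | intermediate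
11 | (2R,3S,4R,5S)-2,5-bis(4-hydroxy-3,5-dimethoxyphenyl)-3,4-dimethyltetrahydrofuran (all-cis, meso; not isolated) | COc1cc([C@@H]2O[C@H](c3cc(OC)c(O)c(OC)c3)[C@H](C)[C@@H]2C)cc(OC)c1O | intermediate
12 | rac-(2R,3S,4R,5R)-2,5-bis(4-hydroxy-3,5-dimethoxyphenyl)-3,4-dimethyltetrahydrofuran (2,3-cis, 3,4-cis, 4,5-trans; not isolated) | COc1cc([C@@H]2O[C@@H](c3cc(OC)c(O)c(OC)c3)[C@H](C)[C@@H]2C)cc(OC)c1O | intermediate
13 | fragransin B1, (2R,3R,4S,5S)-2,5-bis(4-hydroxy-3,5-dimethoxyphenyl)-3,4-dimethyltetrahydrofuran (meso; 2,3-trans, 3,4-cis, 4,5-trans) | COc1cc([C@H]2O[C@@H](c3cc(OC)c(O)c(OC)c3)[C@H](C)[C@@H]2C)cc(OC)c1O | target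

**Step count and risks**

Total step count: 8. Longest linear sequence: 6 steps (1 → 2 → 3 → 4 → 9 → 10 → 13, steps 1, 2, 3, 6, 7, 8).

Steps most likely to fail:

1. Step 6. The secondary α-keto radical may add too slowly to the internal alkene, so that homo-coupling of the ketone radical, allylic H-abstraction from the propenyl methyl of 7, or oxidative degradation of the electron-rich rings takes over. Fallback: the same ring is made from ketone 4 alone by enolate chemistry. Soft enolisation (TMSOTf, Et3N, CH2Cl2, 0 °C) gives the (Z)-trimethylsilyl enol ether F1. Oxidative homo-coupling (Ag2O, DMSO, 65 °C) gives 1,4-bis(4-acetoxy-3,5-dimethoxyphenyl)-2,3-dimethylbutane-1,4-dione F2 as a meso/racemic mixture, which does not matter. Paal–Knorr cyclodehydration (TsOH, toluene, reflux) then returns to the route at furan 9.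

2. Step 7. Hydrogenation may stall at the tetrasubstituted enol ether stage, or run on to hydrogenolysis of the benzylic C–O bonds. Fallback: the cis-dimethyl unit is set on an open chain. Furan 9 is opened oxidatively (mCPBA, CH2Cl2, 0 °C) to the (Z)-ene-1,4-dione F3. Its activated alkene should take up hydrogen in syn fashion (H2, 1 atm, Pd/C, EtOAc, rt) to give the meso-1,4-diketone F4. LiAlH4 (THF, 0 °C) reduces both ketones and removes both acetates to give tetraol F5 (carbinol epimers, which do not matter). Acid-catalysed cyclodehydration (HCl, MeOH, rt) through the p-hydroxybenzyl cation closes the ring under thermodynamic control and rejoins the route at target 13, bypassing 10.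

3. Step 8. The benzylic cation may be captured irreversibly by the other aryl ring (Friedel–Crafts closure to an aryltetralin) faster than the oxygen re-closes, or equilibration may stop at the mono-epimer stage. Fallback: the two benzylic centres are equilibrated through radicals, not cations. Diacetate 10 is subjected to reversible photochemical hydrogen-atom transfer (4CzIPN (cat.), quinuclidine (cat.), 1-adamantanethiol (cat.), blue LED, MeCN, rt). This abstracts and returns only the hydridic, benzylic α-oxygen C2–H and C5–H and should funnel the all-cis isomer to the trans,cis,trans diacetate F6. Mild methanolysis (K2CO3, MeOH, rt) then rejoins the route at target 13.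

**Further compounds**

F1 | step 6 | (Z)-2,6-dimethoxy-4-[1-(trimethylsilyloxy)prop-1-en-1-yl]phenyl acetate | C/C=C(\O[Si](C)(C)C)c1cc(OC)c(OC(C)=O)c(OC)c1
F2 | step 6 | 1,4-bis(4-acetoxy-3,5-dimethoxyphenyl)-2,3-dimethylbutane-1,4-dione (meso/racemic mixture) | CC(C(=O)c1cc(OC)c(OC(C)=O)c(OC)c1)C(C)C(=O)c1cc(OC)c(OC(C)=O)c(OC)c1
F3 | step 7 | (Z)-1,4-bis(4-acetoxy-3,5-dimethoxyphenyl)-2,3-dimethylbut-2-ene-1,4-dione | C/C(C(=O)c1cc(OC)c(OC(C)=O)c(OC)c1)=C(\C)C(=O)c1cc(OC)c(OC(C)=O)c(OC)c1
F4 | step 7 | meso-(2R,3S)-1,4-bis(4-acetoxy-3,5-dimethoxyphenyl)-2,3-dimethylbutane-1,4-dione | C[C@@H](C(=O)c1cc(OC)c(OC(C)=O)c(OC)c1)[C@H](C)C(=O)c1cc(OC)c(OC(C)=O)c(OC)c1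
F5 | step 7 | (2R,3S)-1,4-bis(4-hydroxy-3,5-dimethoxyphenyl)-2,3-dimethylbutane-1,4-diol (mixture of carbinol epimers) | C[C@@H](C(O)c1cc(OC)c(O)c(OC)c1)[C@H](C)C(O)c1cc(OC)c(O)c(OC)c1
F6 | step 8 | (2R,3R,4S,5S)-2,5-bis(4-acetoxy-3,5-dimethoxyphenyl)-3,4-dimethyltetrahydrofuran (meso; 2,3-trans, 3,4-cis, 4,5-trans) | COc1cc([C@H]2O[C@@H](c3cc(OC)c(OC(C)=O)c(OC)c3)[C@H](C)[C@@H]2C)cc(OC)c1OC(C)=O
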